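**Plan**

- Retrosynthesis: the aldehyde carbon is traced back to a methyl group of an isopropenyl side chain (allylic C–H oxidation). The O1–C2 bond of the dihydrobenzofuran is then cut and O1 is rejoined to the isopropenyl carbon, which unveils a trans-3-hydroxy-4-acyloxy-2,2-dimethylchroman.
- Feature used: benzofuran C2 carries both O1 and a branched three-carbon unit. This is the array a 2,2-dimethylchroman gives when its pyran oxygen moves from the gem-dimethyl carbon to the neighbouring carbinol carbon.
- Further cuts: the C4–O ester bond (carboxylic acid plus chromene oxide), the oxirane (chromene), the side-chain ester C–O bond, and the chromene O1–C2 and C4–C4a bonds (4-hydroxyacetophenone plus 3-methylbut-2-enal).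
- Forward order of rings: pyran ring by chromenylation (step 1), oxirane (step 4) opened in step 5, furan ring from the pyran ring by ring contraction (step 6); steps 7 and 8 raise the methyl group to the aldehyde.
- Stereochemistry: side-chain carbinol from asymmetric transfer hydrogenation; acid stereocentre purchased; chroman C3/C4 from Jacobsen–Katsuki epoxidation and anti opening; benzofuran C2 by inversion at chroman C3 in the key step, with old C4 untouched.

Key step: step 6

Remark: (R)-2-methylbutanoic acid 7 is taken as a purchasable single enantiomer; chroman numbering is used up to step 6 and benzofuran numbering afterwards (chroman C3 becomes benzofuran C2, chroman C4 becomes C3).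

**Route**

Step 1
Reactants: 1 4-hydroxyacetophenone; 2 3-methylbut-2-enal
Product: 5 1-(2,2-dimethyl-2H-chromen-6-yl)ethanone, via benzodioxaborin 3 (not isolated), via ortho-quinone methide 4 (not isolated)
Conditions: PhB(OH)2 (1 equiv), propionic acid (cat.), toluene, reflux, Dean–Stark
Reagents that add atoms: none
Why: Boronic acid mediated chromenylation: the aryl boronate delivers the enal to the ortho carbon to give benzodioxaborin 3, which fragments on heating to ortho-quinone methide 4, and oxa-6π electrocyclisation closes the pyran ring; the two ortho positions of 1 are equivalent, so only the 6-acetyl chromene can form.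

Step 2
Reactants: 5 1-(2,2-dimethyl-2H-chromen-6-yl)ethanone
Product: 6 (1R)-1-(2,2-dimethyl-2H-chromen-6-yl)ethanol
Conditions: RuCl[(R,R)-TsDPEN](p-cymene) (1 mol %), HCO2H/Et3N (5:2), 30 °C
Reagents that add atoms: none
Why: Noyori asymmetric transfer hydrogenation of an aryl methyl ketone: the (R,R)-TsDPEN ruthenium hydride adds hydrogen to the Si face of the carbonyl group, as it does with acetophenone, to set the (R)-carbinol, and its outer-sphere hydride transfer leaves the chromene double bond alone.

Step 3
Reactants: 6 (1R)-1-(2,2-dimethyl-2H-chromen-6-yl)ethanol; 7 (2R)-2-methylbutanoic acid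
Product: 8 (1R)-1-(2,2-dimethyl-2H-chromen-6-yl)ethyl (2R)-2-methylbutanoate
Conditions: DCC, DMAP (cat.), CH2Cl2, 0 °C to rt
Reagents that add atoms: none
Why: Steglich esterification: the carbinol C–O bond is not broken, so the (R) centre is retained, and carbodiimide activation at 0 °C does not enolise the simple alkyl-branched acid, so its (R) centre is carried through unchanged.

Step 4
Reactants: 8 (1R)-1-(2,2-dimethyl-2H-chromen-6-yl)ethyl (2R)-2-methylbutanoate
Product: 9 (1R)-1-[(3R,4R)-3,4-epoxy-2,2-dimethyl-3,4-dihydro-2H-chromen-6-yl]ethyl (2R)-2-methylbutanoate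
Conditions: (R,R)-(salen)MnCl [salen = N,N'-bis(3,5-di-tert-butylsalicylidene)cyclohexane-1,2-diaminate; trivalent manganese] (4 mol %), 4-phenylpyridine N-oxide (cat.), aq NaOCl (pH 11.3), CH2Cl2, 0 °C
Reagents that add atoms: sodium hypochlorite, [Na+].[O-]Cl
Why: Jacobsen–Katsuki epoxidation of a 2,2-dimethylchromene, the best substrate class for this catalyst: the (R,R)-complex transfers oxygen to the face of the cis alkene that gives the (3R,4R)-oxide (the (S,S)-complex gives the (3S,4S) series), catalyst control overriding the remote side-chain centres, and the esters tolerate the cold buffered two-phase medium.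

Step 5
Reactants: 9 (1R)-1-[(3R,4R)-3,4-epoxy-2,2-dimethyl-3,4-dihydro-2H-chromen-6-yl]ethyl (2R)-2-methylbutanoate; 10 3-methylbutanoic acid
Product: 11 (3R,4S)-3-hydroxy-2,2-dimethyl-6-[(1R)-1-{[(2R)-2-methylbutanoyl]oxy}ethyl]-3,4-dihydro-2H-chromen-4-yl 3-methylbutanoate
Conditions: acid 10 (5 equiv), i-Pr2NEt (1 equiv), toluene, 40–60 °C
Reagents that add atoms: none
Why: Anti opening of a benzylic epoxide by a carboxylate (SN2-type acidolysis): the ammonium carboxylate attacks C4, which is benzylic and activated by the ortho ring oxygen while C3 is neopentyl, with inversion (4R to 4S) and leaves the C3–O bond intact (3R), giving the trans hydroxy ester, and the excess acid keeps the medium too weakly basic for acyl migration.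

Step 6
Reactants: 11 (3R,4S)-3-hydroxy-2,2-dimethyl-6-[(1R)-1-{[(2R)-2-methylbutanoyl]oxy}ethyl]-3,4-dihydro-2H-chromen-4-yl 3-methylbutanoate
Product: 13 (2R,3S)-5-[(1R)-1-{[(2R)-2-methylbutanoyl]oxy}ethyl]-2-(prop-1-en-2-yl)-2,3-dihydro-1-benzofuran-3-yl 3-methylbutanoate, via C3 triflate 12 (not isolated)
Conditions: Tf2O (1.2 equiv), 2,6-di-tert-butyl-4-methylpyridine (3 equiv), CH2Cl2, −40 °C to rt
Reagents that add atoms: none
Why: Tf2O converts the hindered C3 hydroxyl into triflate 12; in the half-chair with both substituents pseudo-equatorial the C3–OTf bond is antiperiplanar to the ring C2–O1 bond, so O1 displaces triflate from the rear through a bridged aryloxiranium-like transition structure while its bond to the gem-dimethyl carbon ionises, and the hindered pyridine removes a methyl proton to leave the isopropenyl group. The closest known reactions are the dehydrative ring contraction of 2,2-dimethylchroman-3-ols to 2-isopropenyl-2,3-dihydrobenzofurans and the ring-oxygen 1,2-shift of equatorial pyranoside 2-triflates. The furan ring (O1, old C3, old C4, C4a, C8a) closes by a 1,2-shift inside the pyran ring, formally a 3-exo-tet attack of O1 on C3 followed by opening of the three-membered ring at its tertiary carbon, not by an end-to-end cyclisation. The new stereocentre, benzofuran C2, is fixed as R by the substrate through stereospecific inversion at the (3R) carbinol carbon, while the acyloxy carbon is not touched and stays S, so the trans chroman gives the trans dihydrobenzofuran. The step needs the ring oxygen to win over the ester carbonyl, a methyl group and the C4–aryl bond as participating or migrating groups: ester and methyl are anti to the triflate only in the diaxial conformer, which is expected to be the less populated one, the aryl shift would have to pass through a strained fused phenonium ion, elimination toward C4 is excluded because H4 is syn to the triflate, and the non-nucleophilic base in CH2Cl2 offers no external nucleophile to trap the cation.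

Step 7
Reactants: 13 (2R,3S)-5-[(1R)-1-{[(2R)-2-methylbutanoyl]oxy}ethyl]-2-(prop-1-en-2-yl)-2,3-dihydro-1-benzofuran-3-yl 3-methylbutanoate
Product: 14 (2R,3S)-2-(3-hydroxyprop-1-en-2-yl)-5-[(1R)-1-{[(2R)-2-methylbutanoyl]oxy}ethyl]-2,3-dihydro-1-benzofuran-3-yl 3-methylbutanoate
Conditions: SeO2 (cat.), t-BuOOH, CH2Cl2, rt
Reagents that add atoms: tert-butyl hydroperoxide, CC(C)(C)OO (its oxygen is passed on by SeO2)
Why: SeO2 allylic oxidation (ene reaction then [2,3]-sigmatropic shift, catalytic in selenium with t-BuOOH as terminal oxidant): of the two allylic positions the methyl group is attacked, since the ring C2–H is tertiary, hindered and deactivated by O1, and no stereocentre is involved.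

Step 8
Reactants: 14 (2R,3S)-2-(3-hydroxyprop-1-en-2-yl)-5-[(1R)-1-{[(2R)-2-methylbutanoyl]oxy}ethyl]-2,3-dihydro-1-benzofuran-3-yl 3-methylbutanoate
Product: 15 (2R,3S)-5-[(1R)-1-{[(2R)-2-methylbutanoyl]oxy}ethyl]-2-(3-oxoprop-1-en-2-yl)-2,3-dihydro-1-benzofuran-3-yl 3-methylbutanoate
Conditions: MnO2 (excess), CH2Cl2, rt
Reagents that add atoms: none
Why: MnO2 oxidises allylic alcohols selectively to the conjugated aldehydes under neutral conditions, which spares both esters, the allylic aryl ether and all four stereocentres; any aldehyde already formed in step 7 converges on the same product.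

**Compound list**

1 | 4-hydroxyacetophenone | CC(=O)c1ccc(O)cc1 | starting material
2 | 3-methylbut-2-enal | CC(C)=CC=O | starting material
3 | 1-[4-(2-methylprop-1-en-1-yl)-2-phenyl-4H-1,3,2-benzodioxaborinin-6-yl]ethanone (formed in the flask, not isolated) | CC(=O)c1ccc2OB(c3ccccc3)OC(C=C(C)C)c2c1 | intermediate
4 | 4-acetyl-6-(3-methylbut-2-en-1-ylidene)cyclohexa-2,4-dien-1-one, the ortho-quinone methide (formed in the flask, not isolated) | CC(=O)C1=CC(=CC=C(C)C)C(=O)C=C1 | intermediate
5 | 1-(2,2-dimethyl-2H-chromen-6-yl)ethanone | CC(=O)c1ccc2OC(C)(C)C=Cc2c1 | intermediate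
6 | (1R)-1-(2,2-dimethyl-2H-chromen-6-yl)ethanol | CC1(C)C=Cc2cc([C@@H](C)O)ccc2O1 | intermediate
7 | (2R)-2-methylbutanoic acid | CC[C@@H](C)C(=O)O | starting material
8 | (1R)-1-(2,2-dimethyl-2H-chromen-6-yl)ethyl (2R)-2-methylbutanoate | CC1(C)C=Cc2cc([C@@H](C)OC(=O)[C@H](C)CC)ccc2O1 | intermediate
9 | (1R)-1-[(3R,4R)-3,4-epoxy-2,2-dimethyl-3,4-dihydro-2H-chromen-6-yl]ethyl (2R)-2-methylbutanoate (oxirane cis-fused across C3–C4) | CC1(C)Oc2ccc([C@@H](C)OC(=O)[C@H](C)CC)cc2[C@H]3O[C@@H]13 | intermediate
10 | 3-methylbutanoic acid | CC(C)CC(=O)O | starting material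
11 | (3R,4S)-3-hydroxy-2,2-dimethyl-6-[(1R)-1-{[(2R)-2-methylbutanoyl]oxy}ethyl]-3,4-dihydro-2H-chromen-4-yl 3-methylbutanoate (trans) | CC1(C)Oc2ccc([C@@H](C)OC(=O)[C@H](C)CC)cc2[C@H](OC(=O)CC(C)C)[C@H]1O | intermediate
12 | (3R,4S)-2,2-dimethyl-6-[(1R)-1-{[(2R)-2-methylbutanoyl]oxy}ethyl]-3-[(trifluoromethanesulfonyl)oxy]-3,4-dihydro-2H-chromen-4-yl 3-methylbutanoate (formed in the flask, not isolated) | CC1(C)Oc2ccc([C@@H](C)OC(=O)[C@H](C)CC)cc2[C@H](OC(=O)CC(C)C)[C@H]1OS(=O)(=O)C(F)(F)F | intermediate
13 | (2R,3S)-5-[(1R)-1-{[(2R)-2-methylbutanoyl]oxy}ethyl]-2-(prop-1-en-2-yl)-2,3-dihydro-1-benzofuran-3-yl 3-methylbutanoate (trans) | C=C(C)[C@H]1Oc2ccc([C@@H](C)OC(=O)[C@H](C)CC)cc2[C@@H]1OC(=O)CC(C)C | intermediate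
14 | (2R,3S)-2-(3-hydroxyprop-1-en-2-yl)-5-[(1R)-1-{[(2R)-2-methylbutanoyl]oxy}ethyl]-2,3-dihydro-1-benzofuran-3-yl 3-methylbutanoate | C=C(CO)[C@H]1Oc2ccc([C@@H](C)OC(=O)[C@H](C)CC)cc2[C@@H]1OC(=O)CC(C)C | intermediate
15 | (2R,3S)-5-[(1R)-1-{[(2R)-2-methylbutanoyl]oxy}ethyl]-2-(3-oxoprop-1-en-2-yl)-2,3-dihydro-1-benzofuran-3-yl 3-methylbutanoate (CNP0154159.1) | C=C(C=O)[C@H]1Oc2ccc([C@@H](C)OC(=O)[C@H](C)CC)cc2[C@@H]1OC(=O)CC(C)C | target

**Step count and risks**

Total steps: 8. Longest linear sequence: 8 steps (1 to 15).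

Steps most likely to fail, in order of risk:

Step 6. The ring-oxygen shift may be outrun by participation of the C4 ester carbonyl at C3 (acyloxonium formation from the diaxial conformer) or by a methyl shift from the same conformer. The fallback replaces the acyloxy group, for the contraction only, by an aryl ether that cannot reach C3. It sets out from epoxide 9: 4-methoxyphenol and K2CO3 in DMF should open the oxirane at C4 with inversion to give the trans aryl ether alcohol (1R)-1-[(3R,4S)-3-hydroxy-4-(4-methoxyphenoxy)-2,2-dimethyl-3,4-dihydro-2H-chromen-6-yl]ethyl (2R)-2-methylbutanoate F1. Tf2O and the hindered pyridine then take it through its C3 triflate (1R)-1-[(3R,4S)-4-(4-methoxyphenoxy)-2,2-dimethyl-3-[(trifluoromethanesulfonyl)oxy]-3,4-dihydro-2H-chromen-6-yl]ethyl (2R)-2-methylbutanoate F2, which is not isolated, to the ring-contracted aryl ether (1R)-1-[(2R,3S)-3-(4-methoxyphenoxy)-2-(prop-1-en-2-yl)-2,3-dihydro-1-benzofuran-5-yl]ethyl (2R)-2-methylbutanoate F3. (NH4)2Ce(NO3)6 in buffered aqueous acetonitrile at 0 °C removes the aryl group oxidatively to give the alcohol (1R)-1-[(2R,3S)-3-hydroxy-2-(prop-1-en-2-yl)-2,3-dihydro-1-benzofuran-5-yl]ethyl (2R)-2-methylbutanoate F4, and DCC/DMAP esterification with acid 10 comes back to the route at 13.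

Step 5. Ionisation at C4 ahead of carboxylate attack may erode the trans selectivity, and the acyl group may wander from O4 to O3 on prolonged warming. The fallback brings the ester in by acylation instead of by epoxide opening. It sets out from epoxide 9: hydrolysis in aqueous THF with a trace of HClO4 at 0 °C should give the trans diol (1R)-1-[(3R,4S)-3,4-dihydroxy-2,2-dimethyl-3,4-dihydro-2H-chromen-6-yl]ethyl (2R)-2-methylbutanoate F5, from which any cis diol is removed by chromatography. 3-Methylbutanoyl chloride and 2,4,6-collidine in CH2Cl2 at −40 °C are then expected to acylate the benzylic C4 hydroxyl in preference to the C3 hydroxyl, which is shielded by the gem-dimethyl group, at a temperature too low for acyl migration; this comes back to the route at 11.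

Step 7. The selenium-mediated oxidation may stall at partial conversion, over-oxidise, or abstract the ring C2 hydrogen instead of a methyl hydrogen. The fallback functionalises the methyl group by an ene-type chlorination. It sets out from 13: Ca(OCl)2 and solid CO2 in CH2Cl2/water at 0 °C (hypochlorous acid ene reaction) should give the allylic chloride (2R,3S)-2-(3-chloroprop-1-en-2-yl)-5-[(1R)-1-{[(2R)-2-methylbutanoyl]oxy}ethyl]-2,3-dihydro-1-benzofuran-3-yl 3-methylbutanoate F6. N-Methylmorpholine N-oxide with catalytic NaI and NaHCO3 in acetonitrile (Kornblum-type oxidation) then converts the chloride directly into the aldehyde, coming back to the route at 15 and bypassing 14.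

**Further compounds**

F1 | step 6 | (1R)-1-[(3R,4S)-3-hydroxy-4-(4-methoxyphenoxy)-2,2-dimethyl-3,4-dihydro-2H-chromen-6-yl]ethyl (2R)-2-methylbutanoate | CC1(C)Oc2ccc([C@@H](C)OC(=O)[C@H](C)CC)cc2[C@H](Oc2ccc(OC)cc2)[C@H]1O
F2 | step 6 | (1R)-1-[(3R,4S)-4-(4-methoxyphenoxy)-2,2-dimethyl-3-[(trifluoromethanesulfonyl)oxy]-3,4-dihydro-2H-chromen-6-yl]ethyl (2R)-2-methylbutanoate | CC1(C)Oc2ccc([C@@H](C)OC(=O)[C@H](C)CC)cc2[C@H](Oc2ccc(OC)cc2)[C@H]1OS(=O)(=O)C(F)(F)F
F3 | step 6 | (1R)-1-[(2R,3S)-3-(4-methoxyphenoxy)-2-(prop-1-en-2-yl)-2,3-dihydro-1-benzofuran-5-yl]ethyl (2R)-2-methylbutanoate | C=C(C)[C@H]1Oc2ccc([C@@H](C)OC(=O)[C@H](C)CC)cc2[C@@H]1Oc1ccc(OC)cc1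
F4 | step 6 | (1R)-1-[(2R,3S)-3-hydroxy-2-(prop-1-en-2-yl)-2,3-dihydro-1-benzofuran-5-yl]ethyl (2R)-2-methylbutanoate | C=C(C)[C@H]1Oc2ccc([C@@H](C)OC(=O)[C@H](C)CC)cc2[C@@H]1O
F5 | step 5 | (1R)-1-[(3R,4S)-3,4-dihydroxy-2,2-dimethyl-3,4-dihydro-2H-chromen-6-yl]ethyl (2R)-2-methylbutanoate | CC1(C)Oc2ccc([C@@H](C)OC(=O)[C@H](C)CC)cc2[C@H](O)[C@H]1O
F6 | step 7 | (2R,3S)-2-(3-chloroprop-1-en-2-yl)-5-[(1R)-1-{[(2R)-2-methylbutanoyl]oxy}ethyl]-2,3-dihydro-1-benzofuran-3-yl 3-methylbutanoate | C=C(CCl)[C@H]1Oc2ccc([C@@H](C)OC(=O)[C@H](C)CC)cc2[C@@H]1OC(=O)CC(C)C
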